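**Retrosynthetic overview**
- The target is a 3-aroyl-1H-isochromene. Disconnect the C3=C4 bond by an intramolecular aldol condensation, which leads back to an ortho-formyl benzyl phenacyl ether.
- The aldehyde comes from an aryl bromide by Pd reductive carbonylation, so it never meets an organometallic reagent.
- The aryl ketone comes from a Weinreb amide and 2,4-dimethoxyphenylmagnesium bromide.
- The ether comes from a Williamson reaction of 2-bromo-4,5-dimethoxybenzyl alcohol with 2-chloro-N-methoxy-N-methylacetamide.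
- Ring order: both benzene rings are bought; the pyran ring is the only ring formed, and it is closed last.

Assumption: the target has no stereocentre and its only C=C is endocyclic, so it is achiral and "single enantiomer" needs no stereocontrol.

**Route**

Step 1
Reactants: 1 2-bromo-4,5-dimethoxybenzyl alcohol; 2 2-chloro-N-methoxy-N-methylacetamide
Product: 4 2-[(2-bromo-4,5-dimethoxybenzyl)oxy]-N-methoxy-N-methylacetamide, via sodium (2-bromo-4,5-dimethoxyphenyl)methanolate 3 (not isolated)
Conditions: NaH (1.2 equiv), THF, 0 °C; then 2 (1.2 equiv), Bu4NI (cat.), 0 °C → rt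
Reagents that add atoms: none
Why: Williamson ether synthesis, in which the primary benzylic alkoxide displaces chloride from the SN2-activated α-chloro amide faster than it attacks the amide carbonyl; no stereocentre is formed.

Step 2
Reactants: 4 2-[(2-bromo-4,5-dimethoxybenzyl)oxy]-N-methoxy-N-methylacetamide; 5 2,4-dimethoxyphenylmagnesium bromide (commercial 0.5 M THF solution)
Product: 7 2-[(2-bromo-4,5-dimethoxybenzyl)oxy]-1-(2,4-dimethoxyphenyl)ethan-1-one, via bromomagnesium 2-[(2-bromo-4,5-dimethoxybenzyl)oxy]-1-(2,4-dimethoxyphenyl)-1-[methoxy(methyl)amino]ethan-1-olate (chelated tetrahedral adduct, racemic) 6 (not isolated)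
Conditions: 5 (1.3 equiv), THF, 0 °C → rt; then aq. NH4Cl
Reagents that add atoms: none
Why: Weinreb ketone synthesis, in which the N-methoxy magnesium chelate 6 survives until the quench and so stops over-addition, while the aryl bromide and benzyl ether are inert to ArMgBr at 0 °C.

Step 3
Reactants: 7 2-[(2-bromo-4,5-dimethoxybenzyl)oxy]-1-(2,4-dimethoxyphenyl)ethan-1-one
Product: 8 2-{[2-(2,4-dimethoxyphenyl)-2-oxoethoxy]methyl}-4,5-dimethoxybenzaldehyde
Conditions: Pd(OAc)2 (1 mol %), BuPAd2 (3 mol %), TMEDA (1 equiv), CO/H2 (1:1, 5 bar), toluene, 100 °C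
Reagents that add atoms: carbon monoxide, [C-]#[O+]
Why: Pd-catalysed reductive carbonylation (formylation) of an aryl bromide by oxidative addition, CO insertion and hydrogenolysis of the acyl-Pd, under conditions that tolerate aryl ketones and ethers.

Step 4
Reactants: 8 2-{[2-(2,4-dimethoxyphenyl)-2-oxoethoxy]methyl}-4,5-dimethoxybenzaldehyde
Product: 10 (6,7-dimethoxy-1H-isochromen-3-yl)(2,4-dimethoxyphenyl)methanone (target), via (2,4-dimethoxyphenyl)(4-hydroxy-6,7-dimethoxy-3,4-dihydro-1H-isochromen-3-yl)methanone (aldol adduct, racemic diastereomer mixture) 9 (not isolated)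
Conditions: KOH (0.3 equiv), EtOH, rt → 50 °C
Reagents that add atoms: none
Why: Intramolecular Claisen–Schmidt (aldol) condensation, in which the α-alkoxy ketone enolate closes the six-membered ring onto the ortho aldehyde and E1cB loss of water from 9 gives the conjugated C3=C4 enol ether–enone; both stereocentres of 9 are destroyed, so none needs control.

**Compound list**
1 | 2-bromo-4,5-dimethoxybenzyl alcohol | COc1cc(Br)c(CO)cc1OC | starting material
2 | 2-chloro-N-methoxy-N-methylacetamide | CON(C)C(=O)CCl | starting material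
3 | sodium (2-bromo-4,5-dimethoxyphenyl)methanolate | COc1cc(Br)c(C[O-])cc1OC.[Na+] | intermediate
4 | 2-[(2-bromo-4,5-dimethoxybenzyl)oxy]-N-methoxy-N-methylacetamide | CON(C)C(=O)COCc1cc(OC)c(OC)cc1Br | intermediate
5 | 2,4-dimethoxyphenylmagnesium bromide | COc1ccc([Mg]Br)c(OC)c1 | starting material
6 | bromomagnesium 2-[(2-bromo-4,5-dimethoxybenzyl)oxy]-1-(2,4-dimethoxyphenyl)-1-[methoxy(methyl)amino]ethan-1-olate (racemic) | CON(C)C(O[Mg]Br)(COCc1cc(OC)c(OC)cc1Br)c1ccc(OC)cc1OC | intermediate
7 | 2-[(2-bromo-4,5-dimethoxybenzyl)oxy]-1-(2,4-dimethoxyphenyl)ethan-1-one | COc1ccc(C(=O)COCc2cc(OC)c(OC)cc2Br)c(OC)c1 | intermediate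
8 | 2-{[2-(2,4-dimethoxyphenyl)-2-oxoethoxy]methyl}-4,5-dimethoxybenzaldehyde | COc1ccc(C(=O)COCc2cc(OC)c(OC)cc2C=O)c(OC)c1 | intermediate
9 | (2,4-dimethoxyphenyl)(4-hydroxy-6,7-dimethoxy-3,4-dihydro-1H-isochromen-3-yl)methanone (racemic, diastereomer mixture) | COc1ccc(C(=O)C2OCc3cc(OC)c(OC)cc3C2O)c(OC)c1 | intermediate
10 | (6,7-dimethoxy-1H-isochromen-3-yl)(2,4-dimethoxyphenyl)methanone | COc1ccc(C(=O)C2=Cc3cc(OC)c(OC)cc3CO2)c(OC)c1 | target

**Totals**
Total step count: 4. Longest linear sequence: 4 (1 → 4 → 7 → 8 → 10).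

**Three steps most likely to fail**

Step 3 (formylation) is the riskiest. The bromide is electron-rich and ortho-substituted, so hydrodebromination can compete, and the amine base may partly cyclise 8 to 10 in the pot. Any 10 formed is simply carried through step 4. The fallback sets out from 7 and returns at 8. Stille coupling of 7 with tributyl(vinyl)stannane (Pd(PPh3)4, toluene, 110 °C) gives the styrene 1-(2,4-dimethoxyphenyl)-2-[(2-ethenyl-4,5-dimethoxybenzyl)oxy]ethan-1-one F1. Lemieux–Johnson oxidation (OsO4 cat., NaIO4, 2,6-lutidine, dioxane/H2O, rt) dihydroxylates it to the diol 2-{[2-(1,2-dihydroxyethyl)-4,5-dimethoxybenzyl]oxy}-1-(2,4-dimethoxyphenyl)ethan-1-one F2 (racemic, not isolated). Periodate cleaves F2 in the same flask to aldehyde 8.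

Step 1 (Williamson with the chloro Weinreb amide) is next. The alkoxide could attack the amide carbonyl, or base could degrade the N-methoxy amide. The fallback sets out from 1 and returns at 4. Treating 1 with NaH (2.5 equiv) and bromoacetic acid in THF (0 °C → reflux) alkylates alkoxide 3 with sodium bromoacetate, and HCl work-up gives [(2-bromo-4,5-dimethoxybenzyl)oxy]acetic acid F3. CDI (CH2Cl2, rt) converts F3 into the acyl imidazolide 2-[(2-bromo-4,5-dimethoxybenzyl)oxy]-1-(1H-imidazol-1-yl)ethan-1-one F4 (not isolated). Adding N,O-dimethylhydroxylamine hydrochloride then gives Weinreb amide 4.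

Step 2 (Grignard addition) is third. The basic, ortho-substituted aryl Grignard could enolise the α-alkoxy amide, or the reaction could stall. The fallback sets out from 1, bypasses 4, and returns at 7. Purchased 2,4-dimethoxybenzoyl chloride (COc1ccc(C(Cl)=O)c(OC)c1) and trimethylsilyldiazomethane (MeCN/THF, 0 °C → rt) give the diazoketone 2-diazo-1-(2,4-dimethoxyphenyl)ethan-1-one F5. Slow addition of F5 to alcohol 1 with Rh2(OAc)4 (1 mol %) in CH2Cl2 at rt gives ketone 7 by rhodium-carbenoid O–H insertion.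

**Further compounds**
F1 | step 3 | 1-(2,4-dimethoxyphenyl)-2-[(2-ethenyl-4,5-dimethoxybenzyl)oxy]ethan-1-one | COc1ccc(C(=O)COCc2cc(OC)c(OC)cc2C=C)c(OC)c1
F2 | step 3 | 2-{[2-(1,2-dihydroxyethyl)-4,5-dimethoxybenzyl]oxy}-1-(2,4-dimethoxyphenyl)ethan-1-one (racemic) | COc1ccc(C(=O)COCc2cc(OC)c(OC)cc2C(O)CO)c(OC)c1
F3 | step 1 | [(2-bromo-4,5-dimethoxybenzyl)oxy]acetic acid | COc1cc(Br)c(COCC(=O)O)cc1OC
F4 | step 1 | 2-[(2-bromo-4,5-dimethoxybenzyl)oxy]-1-(1H-imidazol-1-yl)ethan-1-one | COc1cc(Br)c(COCC(=O)n2ccnc2)cc1OC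
F5 | step 2 | 2-diazo-1-(2,4-dimethoxyphenyl)ethan-1-one | COc1ccc(C(=O)C=[N+]=[N-])c(OC)c1
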